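The charges differ, 0.30 M of substrate in the teal run and 0.20 M in the new flask, but both were fed over 6.0 min, so I reckoned in shares of the charge and assumed first-order loss of substrate.

| setting | teal | flask |
|---|---|---|
| substrate | 0.30 M (fed, over 6.0 min) | 0.20 M (fed, over 6.0 min) |
| reagent | 3 equiv | 3.00 equiv |
| transfer agent | 0.20 M | 0.200 M |
| initiator | 0.74 mol% | 0.74 mol% |
| remark | run made earlier |  |
| time |  | 30 min |

teal run (percent of the substrate charged)

| time / min | dormant form / % | substrate / % |
|---|---|---|
| 0.500 | 0.1 | 8.1 |
| 1.00 | 0.2 | 16.3 |
| 2.50 | 1.6 | 39.4 |
| 6.00 | 9.3 | 90.6 |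

(scatter of a reading: 0.3 percentage points)

- percentages count the whole charge, also what has not yet gone in
- no earlier run changes the charge of initiator; that part of a forecast is a guess

* concentration of dormant form at 30 min, in M
* concentration of substrate at 30 min, in M

I followed one substrate molecule, whose fork I took to be staying or becoming dormant form. At 6.00 min in the teal run the two readings add to 99.9%, so I took the two as the balance. The surviving share, the part of the charge still present as substrate, read 90.7% at the end of the feed in the teal run. I took substrate in that run to climb roughly linearly during the feed, with a mean of half its final value over the feed, and that gave a one-way constant.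

k = 0.0342 min⁻¹

Ceiling, no further change after the feed: [substrate] = 0.181 M

Floor, one-way loss to 30 min: share 39.9%, [substrate] = 0.0798 M

Could the readings tighten this? In the teal run the dormant form reading rose 5.81-fold from 2.50 min to 6.00 min, against 5.76 for pure square growth. With a scatter of 0.3 percentage points on 1.6%, a way back was neither seen nor excluded, so the bracket stood.

The forecast gave 0.1 M substrate, inside my bracket, and 0.1 M dormant form: “I expect roughly half converted.”

The flask gave 0.146 M substrate, more than the forecast and below my ceiling, and 0.0517 M dormant form.

    initiator → 2 initiating radical (k = 3.70 × 10⁻⁴ s⁻¹)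
    substrate + initiating radical → capped initiator + first chain carrier (k = 6.00 × 10⁶ M⁻¹ s⁻¹)
    reagent + first chain carrier → target + second chain carrier (k = 19000 M⁻¹ s⁻¹)
    substrate + second chain carrier → by-product + first chain carrier (k = 1.20 × 10⁵ M⁻¹ s⁻¹)
    transfer agent + first chain carrier → side product + idle radical (kL = 1.10 × 10⁵ M⁻¹ s⁻¹)
    2 idle radical → ended radicals (k = 1.20 × 10⁹ M⁻¹ s⁻¹)
    2 first chain carrier → ended chains (k = 8.00 × 10⁸ M⁻¹ s⁻¹)
    substrate ⇌ dormant form (K = 0.360, k = 6.90 × 10⁻⁴ s⁻¹)

The neighbouring flask changed one setting: its substrate charge fell to 0.050 M, with equivalents, loadings and time held. The same shares bracketed it between 0.0200 M and 0.0454 M. The relaxation half-life of substrate and dormant form by this step alone is 4.43 min, short against 30 min; taking the two as a balance at equilibrium, the surviving share becomes 73.5%, which makes 0.0367 M. The neighbouring flask held 0.0129 M dormant form and 0.0366 M substrate, 73.3% of its charge.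

Readings and results come from a simulation with made-up constants, noise included.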